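## Analysis of the target

The target 18 is an isoflavan quinone: a chroman (ring A = C4a, C5, C6, C7, C8, C8a; pyran ring = O1, C2, C3, C4, C4a, C8a) with a free hydroxyl on C6 and methoxy groups on C7 and C8, whose C3 is bonded to C5 of a 2,3-dimethoxy-1,4-benzoquinone (ring B). C3 is the only stereocenter (S), so nothing in the molecule can relay it and it has to be set by a reagent or catalyst. Its hydrogen sits on a carbon attached to a quinone ring carbon, γ to a quinone carbonyl, where base can remove it through a quinone methide tautomer, so the molecule must not meet base once ring B is a quinone. The other sensitive groups are the quinone itself, an electrophile whose methoxy groups are vinylogous esters, and ring A, a p-alkoxyphenol that is easily oxidised. The difficulty is that rings A and B carry the same 1,2,3,4-tetraoxygenation pattern but must end at different oxidation levels, joined through the bridge C2–C3–C4 with control at its central carbon. The strategy rests on ring A: with O1 on C8a, the hydroxyl para to it on C6 and methoxy groups on C7 and C8, it has exactly the atoms of a 5-allyl-2,3-dimethoxy-1,4-benzoquinone whose carbonyl oxygen next to the chain has closed onto the chain end C2, the relation of ubiquinone to ubichromenol. Both rings can therefore come from one symmetrical quinone, and ring A needs neither a protecting group nor an oxidation of its own.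

## Retrosynthetic reasoning

**Ring B quinone last (18 ⇒ 17 ⇒ 16).** No skeletal bond is cut. The quinone is traced to hydroquinone 17 and this to the bis(benzyl) ether 16. The C3 hydrogen becomes acidic only when ring B is a quinone, so the oxidation is the last operation and must be neutral. Benzyl is chosen because hydrogenolysis removes it under neutral conditions. What then remains is an oxidation that a mild oxidant performs on a hydroquinone but not on the monophenol of ring A. Methyl ethers on ring B would need an oxidative demethylation that could not tell ring B from ring A.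

**The stereocenter from an alkene (16 ⇒ 15).** The C3–H and C4–H bonds are removed to give chromene 15. C3=C4 in 15 carries ring A on C4 and ring B on C3 trans to each other, because the pyran ring ties C4a and C2 together on the same side. This is the geometry of an α-substituted trans-stilbene, the alkene class that chiral cationic iridium catalysts hydrogenate best. The forward reaction has to add hydrogen to one face of C3 without touching the benzyl ethers.

**Key disconnection, O1–C2 (15 ⇒ 14 ⇒ 13).** Cutting O1–C2 in an electrocyclic sense gives the o-quinone methide 14, and moving one hydrogen back to C4 gives allylquinone 13. This bond is chosen because its cleavage turns ring A into a quinone and the chromene into a 2-arylallyl group at one stroke. In the forward sense the free 6-OH, the pyran ring and the C3=C4 bond all appear in one redox-neutral isomerisation. The forward reaction has to enolise the C4 methylene and close oxygen onto C2.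

**Allyl–quinone bond, C4–C4a (13 ⇒ 12 ⇒ 11 + 2).** The bond between the allyl CH2 and the quinone carbon is the one a Lewis-acid-promoted allyl transfer from tin to a quinone makes. Quinone 2 is symmetrical, so there is one site of attack. The two CH2 ends of the 2-arylallyl group in stannane 11 are equivalent, so allyl transposition is of no consequence. The addition gives hydroquinone 12, which is oxidised to 13 while ring B stays protected.

**Aryl–alkenyl bond, C3–C1' (11 ⇒ 9 ⇒ 7 + 8).** Stannane 11 comes from allylic alcohol 9 by exchange of oxygen for tin. Alcohol 9 is cut between C3 and ring B into aryl boronate 7 and 2-bromoallyl alcohol 8. Compound 8 supplies all three bridge carbons with the right handles: the vinyl bromide for the bond to ring B and the CH2OH that becomes the nucleophilic C4.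

**Ring B from the same quinone (7 ⇒ 6 ⇒ 5 ⇒ 2 + 3; 2 ⇒ 1).** Boronate 7 comes from bromide 6, which is the monobromide of the symmetrical bis(benzyl) ether 5. Ether 5 is the reduced form of quinone 2 carrying two benzyl groups from 3. Quinone 2 is the para-oxidation product of phenol 1, so both oxygenated rings of the target come from 1.

## Alternatives that were turned down

**Alternative 1: Moore ring expansion that builds ring B last.**
- Disconnection: ring B is cut at C1'–C2' (C1' is the quinone carbon on C3) and traced to cyclobutenone A2. A2 is a 4-hydroxy-2,3-dimethoxycyclobutenone carrying at C4 the ethynyl group of an enantiopure chroman with ring A complete and O6 silylated.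
- Forward key step: heating A2 in xylene opens the four-membered ring to a conjugated ketene. The ketene carbon bonds to the alkyne carbon bearing the chromanyl group, and the hydroxyl hydrogen moves to C6' to give quinone A1, the 6-O-silyl ether of 18.
- For it: ring B is born as a quinone with the right substituents, so no selective oxidation and no benzyl groups are needed. On this point it is stronger than the chosen route.
- Against it: the stereocenter must already be in A2, so its chroman half, with a pentasubstituted, non-symmetrical ring A, has to be made first by a separate enantioselective synthesis; this costs more steps and gives up the hidden symmetry. The ring-opened intermediate can also close to a five-membered ring instead of the quinone. The new quinone sits near 140 °C with its epimerisable C3–H, and the final desilylation must avoid basic fluoride.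
- Comparison: the chosen route takes both rings from 2, makes ring A and the pyran by an isomerisation, and sets C3 by catalysis two steps from the end. It pays with a final selective oxidation that A1 would not need.

**Alternative 2: hidden pterocarpan by a quinone–chromene formal [3+2] cycloaddition.**
- Disconnection: the C3–C1' bond, together with a temporary bond from C4 to the oxygen on C2', so that the target is seen as a reductively opened and oxidised pterocarpan.
- Forward key step: quinone 2, bound to a titanium TADDOLate (TiCl2(OiPr)2 plus TADDOL, tetravalent titanium), is attacked at a free ring carbon by C3 of chromene A4. The neighbouring quinone oxygen closes on the benzylic cation at C4 and gives the cis-fused pterocarpan A3. Hydrogenolysis of the benzylic C–O bond and the benzyl ether would give 17, and oxidation 18.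
- For it: the C3–C1' bond and the stereocenter are made in one step from two small partners. It would be clearly shorter and is stronger than the chosen route in convergence.
- Against it: two donor methoxy groups make 2 a weak electrophile and leave the binding to titanium ambiguous. Cyclobutane and bicyclic adducts compete in this manifold. Useful enantioselectivity needs stoichiometric chiral titanium and depends strongly on the substrate. A4 is a very electron-rich styrene that Lewis acids polymerise.
- Comparison: the chosen route is longer, but its bonds come from couplings of well-understood scope and C3 from hydrogenation of a favourable alkene class. Its risk is confined to one isomerisation of a known type.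

**Alternative 3: oxygen-tethered Dötz benzannulation that builds ring A and the pyran together.**
- Disconnection: three bonds of ring A (C8a–C4a, C5–C6, C6–C7), back to the zerovalent chromium pentacarbonyl carbene A6. Its carbene carbon (future C8a) carries a 1,2-dimethoxyvinyl group (C8, C7) and, through oxygen, a chiral chain ending in an alkyne (C4a, C5).
- Forward key step: warming A6 inserts the alkyne and one CO and electrocyclises, closing ring A and the pyran to give A5, which is the same compound as 16.
- For it: the stereocenter is fixed early in the chain by auxiliary-controlled alkylation, independent of a hindered alkene hydrogenation, and the tether dictates the regiochemistry. On the certainty of configuration it is stronger than the chosen route.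
- Against it: A6 combines a heteroatom-rich vinyl carbene with a complex alkoxy group and is delicate to make. Chromium is stoichiometric. Donor-substituted vinyl carbenes are prone to cyclobutenone and furan side paths. Building the chiral chain of A6 adds about six steps before the carbene is assembled.
- Comparison: both routes meet at 16. The chosen one reaches it in nine steps from 1 with catalytic metals only and needs only three carbon-containing building blocks.

Key step: step 8

Remark on the chemistry: which enantiomer of the phosphine–oxazoline ligand gives 3S in step 9 is assumed. The (R)-ligand is written, and its mirror image is used if 16 proves to be 3R.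

## Route

Step 1
Reactants: 1 2,3-dimethoxyphenol
Product: 2 2,3-dimethoxy-1,4-benzoquinone
Conditions: (KO3S)2NO (2.2 equiv), KH2PO4 buffer, H2O/acetone, 0 °C to rt
Reagents that add atoms: potassium nitrosodisulfonate (Fremy's salt), [K+].[K+].[O]N(S(=O)(=O)[O-])S(=O)(=O)[O-]
Why: Teuber oxidation of a phenol with a free para position: hydrogen abstraction gives the phenoxyl radical, a second (KO3S)2NO radical adds at the para carbon, and loss of HN(SO3K)2 gives the p-quinone. Nothing else in 1 is oxidisable under these conditions.

Step 2
Reactants: 2 2,3-dimethoxy-1,4-benzoquinone; 3 benzyl bromide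
Product: 5 1,4-bis(benzyloxy)-2,3-dimethoxybenzene, via 2,3-dimethoxyhydroquinone 4 (not isolated)
Conditions: Na2S2O4, KOH aq, Bu4NBr (cat.), BnBr (2.5 equiv), THF/H2O, rt, N2
Reagents that add atoms: benzyl bromide (the second equivalent of 3), BrCc1ccccc1
Why: Reductive alkylation of a quinone: Na2S2O4 reduces 2 to 4, and each of the two phenoxides takes one benzyl group from 3 by Williamson etherification under phase transfer, so two equivalents of 3 are built into 5. Excess Na2S2O4 keeps the electron-rich dianion from reoxidation until both oxygens are benzylated.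

Step 3
Reactants: 5 1,4-bis(benzyloxy)-2,3-dimethoxybenzene
Product: 6 1,4-bis(benzyloxy)-5-bromo-2,3-dimethoxybenzene
Conditions: NBS (1.05 equiv), MeCN, 0 °C to rt, dark
Reagents that add atoms: N-bromosuccinimide, O=C1CCC(=O)N1Br
Why: Electrophilic aromatic bromination of a tetraalkoxybenzene: the two free ring positions of 5 are equivalent by symmetry, and the first bromine deactivates and shields the second. In polar MeCN without initiator NBS is a Br+ source and leaves the benzylic CH2 groups alone.

Step 4
Reactants: 6 1,4-bis(benzyloxy)-5-bromo-2,3-dimethoxybenzene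
Product: 7 2-[2,5-bis(benzyloxy)-3,4-dimethoxyphenyl]-4,4,5,5-tetramethyl-1,3,2-dioxaborolane
Conditions: B2pin2 (1.3 equiv), Pd(dppf)Cl2 (5 mol %), KOAc, 1,4-dioxane, 90 °C
Reagents that add atoms: bis(pinacolato)diboron, CC1(C)OB(OC1(C)C)B1OC(C)(C)C(C)(C)O1
Why: Miyaura borylation of an aryl bromide with a divalent palladium precatalyst; KOAc promotes transmetalation from B2pin2 without driving biaryl coupling. It places boron without an aryllithium that could attack the ortho benzyl ether by Wittig rearrangement.

Step 5
Reactants: 7 2-[2,5-bis(benzyloxy)-3,4-dimethoxyphenyl]-4,4,5,5-tetramethyl-1,3,2-dioxaborolane; 8 2-bromoprop-2-en-1-ol (2-bromoallyl alcohol)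
Product: 9 2-[2,5-bis(benzyloxy)-3,4-dimethoxyphenyl]prop-2-en-1-ol
Conditions: Pd(PPh3)4 (5 mol %), K2CO3, 1,4-dioxane/H2O, 85 °C
Reagents that add atoms: none
Why: Suzuki–Miyaura coupling of an aryl boronate with an alkenyl bromide on zerovalent palladium; the free primary alcohol of 8 is tolerated in aqueous K2CO3. The coupling forms the C3–C1' bond and brings in the whole C2–C3–C4 bridge.

Step 6
Reactants: 9 2-[2,5-bis(benzyloxy)-3,4-dimethoxyphenyl]prop-2-en-1-ol
Product: 11 tributyl{2-[2,5-bis(benzyloxy)-3,4-dimethoxyphenyl]prop-2-en-1-yl}stannane, via allyl mesylate 10 (not isolated)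
Conditions: n-BuLi (1.0 equiv), THF, −78 °C; MsCl, −78 °C; then Bu3SnLi (from Bu3SnH and LiN(iPr)2, THF, 0 °C), −78 to 0 °C
Reagents that add atoms: methanesulfonyl chloride, CS(=O)(=O)Cl (its atoms stay in 10 only); tributylstannyllithium, [Li][Sn](CCCC)(CCCC)CCCC, made in the flask from tributyltin hydride, CCCC[SnH](CCCC)CCCC
Why: One-pot conversion of an allylic alcohol into an allylstannane: the lithium alkoxide is mesylated cold and the mesylate is displaced by the stannyl anion. Direct and allylic displacement give the same compound because the two CH2 ends of the 2-arylallyl unit are equivalent.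

Step 7
Reactants: 11 tributyl{2-[2,5-bis(benzyloxy)-3,4-dimethoxyphenyl]prop-2-en-1-yl}stannane; 2 2,3-dimethoxy-1,4-benzoquinone
Product: 13 5-{2-[2,5-bis(benzyloxy)-3,4-dimethoxyphenyl]prop-2-en-1-yl}-2,3-dimethoxy-1,4-benzoquinone, via allylhydroquinone 12 (not isolated)
Conditions: BF3·OEt2 (1.5 equiv), 2 (1.3 equiv), CH2Cl2, −78 °C; sat. NaHCO3 aq at −78 °C; crude 12: Ag2O, MgSO4, Et2O, rt
Reagents that add atoms: none
Why: Lewis-acid-promoted allylation of a quinone by an allylstannane, then oxidation of the hydroquinone: BF3 activates 2, the allyl group is transferred to a carbonyl carbon or to C5, and sigmatropic shift and enolisation converge on 12. The symmetry of 2 and of the allyl ends allows only one constitution, and the cold quench protects the benzyl ethers and the electron-rich styrene from acid.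

Step 8
Reactants: 13 5-{2-[2,5-bis(benzyloxy)-3,4-dimethoxyphenyl]prop-2-en-1-yl}-2,3-dimethoxy-1,4-benzoquinone
Product: 15 3-[2,5-bis(benzyloxy)-3,4-dimethoxyphenyl]-7,8-dimethoxy-2H-chromen-6-ol, via o-quinone methide 14 (not isolated)
Conditions: pyridine (degassed), 110 °C, Ar, 0.02 M, dark
Reagents that add atoms: none
Why: Base-induced isomerisation of an allylquinone to a 2H-chromen-6-ol, the reaction type that turns ubiquinone into ubichromenol. Pyridine removes a hydrogen from the C4 methylene, which is doubly allylic and vinylogous to the carbonyl on the future C6, and protonation of the extended enolate on that oxygen gives the o-quinone methide 14. In 14 the bonds C8a=O1, C4a=C4 and C3=C2 make up a 1-oxatriene, and a thermal disrotatory oxa-6π electrocyclisation joins O1 to C2, closing the six-membered pyran ring in a pericyclic mode without ionic intermediates. No stereocenter is formed. The step needs regioselectivity between the two quinone oxygens, and the substrate secures it because only the carbonyl next to the side chain is part of the oxatriene and can reach C2. The geometry is favourable: the conformer that turns the CH2 terminus towards the carbonyl puts the bulky ring B outside, and the E isomer of 14, which cannot close, returns to 13 by the reverse tautomerisation. Aromatisation of ring A and conjugation of the new C3=C4 bond with both arenes pull the equilibria to 15, and since the change is redox-neutral nothing that could touch the benzyl-protected ring B is present. Air is excluded because 15 is an electron-rich chromenol.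

Step 9
Reactants: 15 3-[2,5-bis(benzyloxy)-3,4-dimethoxyphenyl]-7,8-dimethoxy-2H-chromen-6-ol
Product: 16 (3S)-3-[2,5-bis(benzyloxy)-3,4-dimethoxyphenyl]-7,8-dimethoxy-3,4-dihydro-2H-chromen-6-ol
Conditions: [Ir(cod)((R)-tBu-PHOX)]BArF (2 mol %; tBu-PHOX = 4-tert-butyl-2-[2-(diphenylphosphanyl)phenyl]-4,5-dihydrooxazole, BArF = B[3,5-(CF3)2C6H3]4), H2 (50 bar), CH2Cl2, rt
Reagents that add atoms: none
Why: Asymmetric hydrogenation of an unfunctionalised trisubstituted alkene by a cationic monovalent iridium P,N complex in a non-coordinating solvent; C3=C4 of 15 is an α-substituted trans-stilbene held in a ring, the class these catalysts reduce best. The chiral pocket of the ligand selects the face of C3 that receives hydrogen and so sets the 3S center by catalyst control; benzyl ethers are not cleaved.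

Step 10
Reactants: 16 (3S)-3-[2,5-bis(benzyloxy)-3,4-dimethoxyphenyl]-7,8-dimethoxy-3,4-dihydro-2H-chromen-6-ol
Product: 18 5-[(3S)-6-hydroxy-7,8-dimethoxy-3,4-dihydro-2H-chromen-3-yl]-2,3-dimethoxy-1,4-benzoquinone (target), via ring B hydroquinone 17 (not isolated)
Conditions: H2 (1 atm), Pd/C, EtOAc, rt; filter under Ar; Ag2O (1.2 equiv), Na2SO4, Et2O/EtOAc, rt, 30 min
Reagents that add atoms: none
Why: Hydrogenolysis of the two benzyl aryl ethers, then oxidation of the hydroquinone by Ag2O: the tetraoxygenated hydroquinone of ring B is oxidised far more easily than the monophenol of ring A, which cannot become a quinone without breaking the O1–C2 bond. Both operations are neutral, so C3, acidic once ring B is a quinone, keeps its configuration.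

## Compound list

1 | 2,3-dimethoxyphenol | COc1cccc(O)c1OC | starting material
2 | 2,3-dimethoxy-1,4-benzoquinone | COC1=C(OC)C(=O)C=CC1=O | intermediate
3 | benzyl bromide | BrCc1ccccc1 | starting material
4 | 2,3-dimethoxybenzene-1,4-diol (2,3-dimethoxyhydroquinone) | COc1c(O)ccc(O)c1OC | intermediate
5 | 1,4-bis(benzyloxy)-2,3-dimethoxybenzene | COc1c(OCc2ccccc2)ccc(OCc2ccccc2)c1OC | intermediate
6 | 1,4-bis(benzyloxy)-5-bromo-2,3-dimethoxybenzene | Brc1cc(OCc2ccccc2)c(OC)c(OC)c1OCc1ccccc1 | intermediate
7 | 2-[2,5-bis(benzyloxy)-3,4-dimethoxyphenyl]-4,4,5,5-tetramethyl-1,3,2-dioxaborolane | CC1(C)OB(OC1(C)C)c1cc(OCc2ccccc2)c(OC)c(OC)c1OCc1ccccc1 | intermediate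
8 | 2-bromoprop-2-en-1-ol (2-bromoallyl alcohol) | OCC(Br)=C | starting material
9 | 2-[2,5-bis(benzyloxy)-3,4-dimethoxyphenyl]prop-2-en-1-ol | OCC(=C)c1cc(OCc2ccccc2)c(OC)c(OC)c1OCc1ccccc1 | intermediate
10 | 2-[2,5-bis(benzyloxy)-3,4-dimethoxyphenyl]prop-2-en-1-yl methanesulfonate | CS(=O)(=O)OCC(=C)c1cc(OCc2ccccc2)c(OC)c(OC)c1OCc1ccccc1 | intermediate
11 | tributyl{2-[2,5-bis(benzyloxy)-3,4-dimethoxyphenyl]prop-2-en-1-yl}stannane | CCCC[Sn](CCCC)(CCCC)CC(=C)c1cc(OCc2ccccc2)c(OC)c(OC)c1OCc1ccccc1 | intermediate
12 | 5-{2-[2,5-bis(benzyloxy)-3,4-dimethoxyphenyl]prop-2-en-1-yl}-2,3-dimethoxybenzene-1,4-diol | COc1c(O)cc(CC(=C)c2cc(OCc3ccccc3)c(OC)c(OC)c2OCc2ccccc2)c(O)c1OC | intermediate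
13 | 5-{2-[2,5-bis(benzyloxy)-3,4-dimethoxyphenyl]prop-2-en-1-yl}-2,3-dimethoxy-1,4-benzoquinone | COC1=C(OC)C(=O)C(CC(=C)c2cc(OCc3ccccc3)c(OC)c(OC)c2OCc2ccccc2)=CC1=O | intermediate
14 | (6Z)-6-{2-[2,5-bis(benzyloxy)-3,4-dimethoxyphenyl]prop-2-en-1-ylidene}-4-hydroxy-2,3-dimethoxycyclohexa-2,4-dien-1-one | COC1=C(OC)C(=O)/C(=C\C(=C)c2cc(OCc3ccccc3)c(OC)c(OC)c2OCc2ccccc2)C=C1O | intermediate
15 | 3-[2,5-bis(benzyloxy)-3,4-dimethoxyphenyl]-7,8-dimethoxy-2H-chromen-6-ol | COc1c(O)cc2C=C(COc2c1OC)c1cc(OCc2ccccc2)c(OC)c(OC)c1OCc1ccccc1 | intermediate
16 | (3S)-3-[2,5-bis(benzyloxy)-3,4-dimethoxyphenyl]-7,8-dimethoxy-3,4-dihydro-2H-chromen-6-ol | COc1c(OC)c(OCc2ccccc2)cc([C@H]2COc3c(cc(O)c(OC)c3OC)C2)c1OCc1ccccc1 | intermediate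
17 | 5-[(3S)-6-hydroxy-7,8-dimethoxy-3,4-dihydro-2H-chromen-3-yl]-2,3-dimethoxybenzene-1,4-diol | COc1c(OC)c(O)cc([C@H]2COc3c(cc(O)c(OC)c3OC)C2)c1O | intermediate
18 | 5-[(3S)-6-hydroxy-7,8-dimethoxy-3,4-dihydro-2H-chromen-3-yl]-2,3-dimethoxy-1,4-benzoquinone | COC1=C(OC)C(=O)C([C@H]2COc3c(cc(O)c(OC)c3OC)C2)=CC1=O | target

## Step count and least certain steps

Total step count: 10. Longest linear sequence: 10 steps (1 → 2 → 5 → 6 → 7 → 9 → 11 → 13 → 15 → 16 → 18). Quinone 2 enters a second time in step 7.

**Step 8 (key step).**
- What may go wrong: enolisation of the C4 methylene may be slower than base-induced decomposition of the methoxyquinone (attack at the vinylogous ester positions, redox disproportionation). The quinone methide may dimerise or add nucleophiles before it closes. The chromenol may autoxidise during work-up.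
- Fallback (sets out from 9 and 4, comes back at 15): the same oxatriene is produced by forming the C4–C4a bond, under non-basic conditions and with no quinone in the flask. Alcohol 9 is oxidised with MnO2 (CH2Cl2, rt) to the enal 2-[2,5-bis(benzyloxy)-3,4-dimethoxyphenyl]prop-2-enal F1, which is used at once. Hydroquinone 4, here isolated after Na2S2O4 reduction of 2, is heated in excess with F1 and PhB(OH)2 (cat. propionic acid, toluene, reflux, water separator). The aryl boronate delivers the aldehyde carbon to the ortho position and gives the benzodioxaborin 4-{1-[2,5-bis(benzyloxy)-3,4-dimethoxyphenyl]ethenyl}-7,8-dimethoxy-2-phenyl-4H-1,3,2-benzodioxaborinin-6-ol F2. On continued heating F2 expels phenylboronic acid to give 14 and from it 15. This is the phenylboronic acid-mediated chromene synthesis from phenols and enals. Excess 4 suppresses a second annulation.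

**Step 9.**
- What may go wrong: slow or incomplete hydrogen uptake because the ortho benzyloxy group of ring B shields the alkene and the free phenol binds to the cationic iridium hydride, and insufficient facial selectivity for the same steric reason.
- Fallback (sets out from 15, comes back at 17): C3 is set by reduction of a ketone with dynamic kinetic resolution instead of by alkene hydrogenation.
  - Benzylation of 15 (BnBr, K2CO3, DMF) gives 6-(benzyloxy)-3-[2,5-bis(benzyloxy)-3,4-dimethoxyphenyl]-7,8-dimethoxy-2H-chromene F3.
  - Hydroboration–oxidation (BH3·SMe2, THF; NaBO3) puts oxygen on the less substituted C4 and gives the racemic trans alcohol (3RS,4SR)-6-(benzyloxy)-3-[2,5-bis(benzyloxy)-3,4-dimethoxyphenyl]-7,8-dimethoxychroman-4-ol F4.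
  - Dess–Martin periodinane gives the racemic ketone 6-(benzyloxy)-3-[2,5-bis(benzyloxy)-3,4-dimethoxyphenyl]-7,8-dimethoxychroman-4-one F5, whose C3 epimerises readily because it is α to the ketone and benzylic.
  - Asymmetric transfer hydrogenation with RuCl[(S,S)-TsDPEN](p-cymene), a divalent ruthenium catalyst, in HCO2H/Et3N reduces one of the interconverting enantiomers faster. It should give the cis alcohol (3S,4S)-6-(benzyloxy)-3-[2,5-bis(benzyloxy)-3,4-dimethoxyphenyl]-7,8-dimethoxychroman-4-ol F6. The mirror-image catalyst is taken if the opposite sense is found.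
  - Hydrogenolysis (H2, Pd/C, EtOH/AcOH) removes the three benzyl groups and the benzylic C4 hydroxyl and gives 17, which is oxidised as in step 10.

**Step 7.**
- What may go wrong: the Lewis acid may close the new ortho-hydroxy styrene to a dihydrobenzofuran, the stannane may be protonated before it transfers the allyl group, or a second allylation may occur after redox exchange between 12 and 2.
- Fallback (sets out from 10 and 4, comes back at 12): the C4–C4a bond is made by a sigmatropic shift without Lewis acid. Mesylate 10, made from 9 with MsCl/Et3N and used crude, alkylates an excess of isolated 4 (K2CO3, acetone, N2) to the mono ether 4-({2-[2,5-bis(benzyloxy)-3,4-dimethoxyphenyl]prop-2-en-1-yl}oxy)-2,3-dimethoxyphenol F7. Aromatic Claisen rearrangement of F7 (N,N-diethylaniline, 190 °C) moves the allyl group to the only free ortho carbon and gives 12. The Ag2O oxidation of step 7 then gives 13.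

**Step 10.**
- What may go wrong: oxidative coupling of the ring A phenol if the oxidant is not confined to ring B, and loss of configuration at C3 by enolisation of the finished quinone on the basic oxide surface.
- Fallback (sets out from 16, comes back at 18): the ring A phenol is masked before ring B is unveiled.
  - Ac2O/pyridine gives (3S)-3-[2,5-bis(benzyloxy)-3,4-dimethoxyphenyl]-7,8-dimethoxychroman-6-yl acetate F8.
  - H2, Pd/C gives (3S)-3-(2,5-dihydroxy-3,4-dimethoxyphenyl)-7,8-dimethoxychroman-6-yl acetate F9, which is not isolated.
  - A short Ag2O oxidation gives (3S)-3-(4,5-dimethoxy-3,6-dioxocyclohexa-1,4-dien-1-yl)-7,8-dimethoxychroman-6-yl acetate F10.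
  - Acid-catalysed methanolysis (HCl in MeOH, 0 °C) removes the acetate without base and gives 18. Exchange of the quinone methoxy groups with the solvent is degenerate under these conditions.

## Further compounds

F1 | step 8 | 2-[2,5-bis(benzyloxy)-3,4-dimethoxyphenyl]prop-2-enal | O=CC(=C)c1cc(OCc2ccccc2)c(OC)c(OC)c1OCc1ccccc1
F2 | step 8 | 4-{1-[2,5-bis(benzyloxy)-3,4-dimethoxyphenyl]ethenyl}-7,8-dimethoxy-2-phenyl-4H-1,3,2-benzodioxaborinin-6-ol (racemic) | COc1c(O)cc2C(OB(Oc2c1OC)c1ccccc1)C(=C)c1cc(OCc2ccccc2)c(OC)c(OC)c1OCc1ccccc1
F3 | step 9 | 6-(benzyloxy)-3-[2,5-bis(benzyloxy)-3,4-dimethoxyphenyl]-7,8-dimethoxy-2H-chromene | COc1c(OCc2ccccc2)cc2C=C(COc2c1OC)c1cc(OCc2ccccc2)c(OC)c(OC)c1OCc1ccccc1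
F4 | step 9 | (3RS,4SR)-6-(benzyloxy)-3-[2,5-bis(benzyloxy)-3,4-dimethoxyphenyl]-7,8-dimethoxychroman-4-ol (trans, racemic; one enantiomer drawn) | O[C@@H]1[C@@H](c2cc(OCc3ccccc3)c(OC)c(OC)c2OCc2ccccc2)COc2c(OC)c(OC)c(OCc3ccccc3)cc21
F5 | step 9 | 6-(benzyloxy)-3-[2,5-bis(benzyloxy)-3,4-dimethoxyphenyl]-7,8-dimethoxychroman-4-one (racemic) | O=C1C(c2cc(OCc3ccccc3)c(OC)c(OC)c2OCc2ccccc2)COc2c(OC)c(OC)c(OCc3ccccc3)cc21
F6 | step 9 | (3S,4S)-6-(benzyloxy)-3-[2,5-bis(benzyloxy)-3,4-dimethoxyphenyl]-7,8-dimethoxychroman-4-ol (cis) | O[C@H]1[C@@H](c2cc(OCc3ccccc3)c(OC)c(OC)c2OCc2ccccc2)COc2c(OC)c(OC)c(OCc3ccccc3)cc21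
F7 | step 7 | 4-({2-[2,5-bis(benzyloxy)-3,4-dimethoxyphenyl]prop-2-en-1-yl}oxy)-2,3-dimethoxyphenol | COc1c(O)ccc(OCC(=C)c2cc(OCc3ccccc3)c(OC)c(OC)c2OCc2ccccc2)c1OC
F8 | step 10 | (3S)-3-[2,5-bis(benzyloxy)-3,4-dimethoxyphenyl]-7,8-dimethoxychroman-6-yl acetate | COc1c(OC)c(OCc2ccccc2)cc([C@H]2COc3c(cc(OC(C)=O)c(OC)c3OC)C2)c1OCc1ccccc1
F9 | step 10 | (3S)-3-(2,5-dihydroxy-3,4-dimethoxyphenyl)-7,8-dimethoxychroman-6-yl acetate | COc1c(OC)c(O)cc([C@H]2COc3c(cc(OC(C)=O)c(OC)c3OC)C2)c1O
F10 | step 10 | (3S)-3-(4,5-dimethoxy-3,6-dioxocyclohexa-1,4-dien-1-yl)-7,8-dimethoxychroman-6-yl acetate | COC1=C(OC)C(=O)C([C@H]2COc3c(cc(OC(C)=O)c(OC)c3OC)C2)=CC1=O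
A1 | alternative 1 | 5-[(3S)-6-{[tert-butyl(dimethyl)silyl]oxy}-7,8-dimethoxychroman-3-yl]-2,3-dimethoxy-1,4-benzoquinone | COC1=C(OC)C(=O)C([C@H]2COc3c(cc(O[Si](C)(C)C(C)(C)C)c(OC)c3OC)C2)=CC1=O
A2 | alternative 1 | 4-{[(3S)-6-{[tert-butyl(dimethyl)silyl]oxy}-7,8-dimethoxychroman-3-yl]ethynyl}-4-hydroxy-2,3-dimethoxycyclobut-2-en-1-one | COC1=C(OC)C(O)(C#C[C@H]2COc3c(cc(O[Si](C)(C)C(C)(C)C)c(OC)c3OC)C2)C1=O
A3 | alternative 2 | (6aS,11aS)-2-(benzyloxy)-3,4,9,10-tetramethoxypterocarpan-8-ol | COc1c(OC)c(O)cc2c1O[C@@H]1c3cc(OCc4ccccc4)c(OC)c(OC)c3OC[C@@H]12
A4 | alternative 2 | 6-(benzyloxy)-7,8-dimethoxy-2H-chromene | COc1c(OCc2ccccc2)cc2C=CCOc2c1OC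
A5 | alternative 3 | (3S)-3-[2,5-bis(benzyloxy)-3,4-dimethoxyphenyl]-7,8-dimethoxychroman-6-ol (identical with 16) | COc1c(OC)c(OCc2ccccc2)cc([C@H]2COc3c(cc(O)c(OC)c3OC)C2)c1OCc1ccccc1
A6 | alternative 3 | pentacarbonyl[{[(2S)-2-[2,5-bis(benzyloxy)-3,4-dimethoxyphenyl]pent-4-yn-1-yl]oxy}(1,2-dimethoxyethenyl)methylidene]chromium | O=C=[Cr](=C=O)(=C=O)(=C=O)(=C=O)=C(OC[C@@H](CC#C)c1cc(OCc2ccccc2)c(OC)c(OC)c1OCc1ccccc1)C(OC)=COC
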